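I began from a leftover. The partner took left-handed substrate faster than right-handed substrate (14 /M/s against 0.75 /M/s), so what stayed behind had to lean to the right, and I wanted to know what that lean cost.

| setting | maple | larch | elm | alder |
|---|---|---|---|---|
| left-handed substrate | 5.0 mM | 5.0 mM | 5.0 mM | 5.0 mM |
| partner | 2.20 equiv | 2.20 equiv | 2.20 equiv | 2.20 equiv |
| right-handed substrate | 5.0 mM | 5.0 mM | 5.0 mM | 5.0 mM |
| temperature | −20 °C | 10 °C | −5 °C |  |
| time | 5.0 s | 5.0 s | 5.0 s | 5.0 s |
| remark |  |  |  | at 10 °C until 1.5 s, from then on at −20 °C |

    partner + left-handed substrate → left-handed product (k1 = 14 /M/s, Ea1 = 41.0 kJ/mol)
    partner + right-handed substrate → right-handed product (k2 = 0.75 /M/s, Ea2 = 43.0 kJ/mol)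
    left-handed substrate ⇌ achiral form (K3 = 1.2, k3 = 0.18 /s, Ea3 = 62.0 kJ/mol, ΔH3 = −43.0 kJ/mol)
    right-handed substrate ⇌ achiral form (K3 = 1.2, k3 = 0.18 /s, Ea3 = 62.0 kJ/mol, ΔH3 = −43.0 kJ/mol)
    achiral form → waste (k5 = 0.0060 /s, Ea5 = 68.0 kJ/mol)
    partner → decomposed reagent (k6 = 0.11 /s, Ea6 = 64.0 kJ/mol)
    achiral form → side product (k7 = 0.51 /s, Ea7 = 67.0 kJ/mol)
    partner → decomposition product (k8 = 8.2 × 10⁻⁵ /s, Ea8 = 86.0 kJ/mol)
    (constants at −20 °C)

- partner is single-handed; left-handed substrate and right-handed substrate are mirror images of each other, charged as a racemate, each of them at the stated concentration
- the constants hold at −20 °C; other temperatures follow from the activation energies and enthalpies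
- an excess is below zero if the other one leads
- the handed part of partner does not stay in what it makes, so the products of the two hands are mirror images too

* the flask that comes out highest in excess of left-handed product over right-handed product, or "all alike" when all lie within 1.5 percentage points (maple / larch / elm / alder / all alike)
* excess of left-handed product over right-handed product at the end, maple
* excess of left-handed product over right-handed product at the end, larch
* excess of left-handed product over right-handed product at the end, elm
* excess of left-handed product over right-handed product at the end, alder

My first way compared rates at the first moment. With equal substrates, the products form in the ratio of the two rate constants, the selectivity factor s, which in maple is 18.7. The excess of what forms is then (s − one)/(s + one), or 89.8%. This is a ceiling, since a lean to the right lowers the ratio. In larch, s is 16.9 and the ceiling 88.8%.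

My second way asked how that comparison drifts. The achiral form refills both hands alike, so the lean stops growing where each substrate, times its total loss constant to the partner and to the achiral form, gives the same flow. With the charged partner 11.0 mM, this gives maple a left-to-right substrate ratio of 0.564, the balance ratio, written ρ. Multiplying s by ρ gives a floor of 82.6%. In larch, ρ is 0.784 and the floor 86.0%.

The two ways parted, so I asked which one cheated. Each did, in its own direction. The first held the substrates equal, while the second put the balance in place at the first instant and kept the partner at its charge. In maple the ratio closes on ρ over about 2.99 s, set against a run of 5.0 s, and a falling partner raises ρ. I therefore committed to the stretch between midpoint and ceiling: 86.2% to 89.8% for maple, and 87.4% to 88.8% for larch. Elm lay between them in temperature, so I placed it in the same band. In alder at 10 °C, the step to decomposed reagent by itself halves the partner in 0.251 s, shorter than the 1.5 s before the change, so I took alder for larch. The ceilings lay 1 percentage point apart, inside the margin, and warming lowered the ceiling while it raised the floor. That proved nothing, but I said all alike.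

The forecast gave 87.7% for maple, 87.8% for larch, 87.7% for elm and 87.8% for alder, and so all alike. It stepped each flask through by hand, with substrate ratios near 0.8 in the cold and 0.9 in the warm, and judged: “These effects nearly cancel.” Where I gave bands, it gave points.

The simulation gave 87.7% for maple, 87.9% for larch, 87.7% for elm and 87.9% for alder, so all alike, as the forecast said. At 5.00 s, maple still held 34% of its left-handed substrate and 51% of its right-handed substrate. Read back through s, maple's excess corresponds to a mean substrate ratio of 0.821, which stood above ρ and below one.

Then I took the neighbour of elm with 8.80 equiv of partner, 44.0 mM. There ρ falls to 0.375, and with s at 17.7 the band runs from 73.8% to 89.3%. The computed flask gave 82.4%, above that floor and below that ceiling.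

The rate constants were set for the occasion, and the outcome is calculated.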